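(All constants are assumed, and the outcome is calculated.)

A leftover of substrate is what we look for in this flask. Partner and substrate are charged one for one, so each partner quenched by the protic impurity leaves one substrate with no partner to meet.

substrate 0.33 M (fed, over 50 min); partner 1.00 equiv; protic impurity 0.165 M; initiator 0.5 mol%; time 3.0 d

    2 second chain carrier → ended chains (k1 = 7 × 10⁸ M⁻¹ s⁻¹)
    partner + protic impurity → quenched reagent (k2 = 0.723 M⁻¹ h⁻¹)
    initiator → 2 initiating radical (k3 = 6.55 × 10⁻⁴ h⁻¹)
    partner + first chain carrier → product + second chain carrier (k4 = 67600 M⁻¹ s⁻¹)
    substrate + initiating radical → capped initiator + first chain carrier (k5 = 4.64 × 10⁵ M⁻¹ s⁻¹)
    substrate + second chain carrier → by-product + first chain carrier (k6 = 50500 M⁻¹ s⁻¹)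

- two of one species on the left: rate k times its square, two consumed each time
- the reaction counts as stopped when no species that holds the substrate changes by six tenths of a point or more over the second half of the time
- run time (flask): 3.0 d

1. the state of affairs at 3.0 d: stopped, and by what, or still going (all of the substrate has reacted / it is still moving / forward and back rates have come level / the partner has run out first)
2. part of the substrate gone at 3.0 d
3. the product standing at 3.0 d, as a percentage of the substrate charged

We want the pace of the chain first. The initiator has a half-life of 44 d against a run of 3.0 d, so it feeds radicals steadily, like a constant inflow to a tank. Carriers are lost by ending in pairs from the second chain carrier, and while partner stands we set inflow equal to drain, which gives 6.55 × 10⁻¹⁰ M of second chain carrier. Substrate then decays pseudo-first-order, through its step with the second chain carrier, with constant 0.119 h⁻¹, a time constant of 8.40 h. That is well inside the run, and the feed is shorter, so we ignore the feed. Partner is quenched with constant 0.119 h⁻¹.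

Now we divide the quench rate by the chain rate, and time drops out. With partner and substrate equal, they cancel and the ratio is 1.00. This is the quench share: partner quenched per substrate consumed. Partner stands in its numerator, so the share falls to nothing as partner, the limiting reagent, runs out. We take the mean of the two ends, 0.501. Consumed substrate plus quenched partner must equal the partner charge, so we expect the partner to run out first, with conversion 66.6% and product 66.6%, one product per substrate consumed.

The forecast says the partner has run out first, with 69.5% gone and 69.4% of product, on the ground that “With no partner the chain cannot turn over”. Its conversion is higher than ours.

The flask gives the partner has run out first, with 70.0% gone and 70.0% of product, so the forecast stands within its margins. At 3.00 d the flask holds 0% of its partner and 0.0992 M of quenched reagent. Quenched reagent over product gives a mean quench share of 0.430 in this flask, against our 0.501.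

A neighbour flask charged with 0.250 equiv of partner starts at a quench share of 0.250. Its mean of 0.125 gives a conversion of 22.2%. That neighbour reaches 21.4% with 0% of its partner left.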